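**Strategy.** The target is a C2-symmetric dimer, cut at the central C–C bond of the tetraene into two identical cyclohexenols. Each cyclohex-3-en-1-ol ring (C1 carbinol, C2 quaternary, C3=C4, C5 and C6 methylenes) shows C1–OH cis to the C2 side chain next to the C3=C4 bond: the retron of an anti-SN2′ opening of a 7-oxanorbornene whose oxygen bridge spans C1 and C4. The key step, a Diels–Alder reaction of a 2,4-disubstituted furan with 1,2-bis(phenylsulfonyl)ethene (an ethylene equivalent after desulfonylation and diimide reduction), forms C4–C5 and C6–C1 at once and installs this temporary C4–O bond, which later leaves as methyl enters C2.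

Key step: step 4

Remark: compounds 8 to 11 are racemic and are drawn as the enantiomer that is carried on after step 8; ring positions are numbered as in cyclohex-3-en-1-ol.

**Step 1**
Reactants: 1 4-bromofuran-2-carbaldehyde; 2 5-bromo-2-methylpent-2-ene
Product: 4 4-(4-methylpent-3-en-1-yl)furan-2-carbaldehyde, via alkylzinc bromide 3 (not isolated)
Conditions: 2, Zn (activated with TMSCl and BrCH2CH2Br), LiCl, THF, 50 °C; then 1, Pd(OAc)2 (2 mol %), SPhos (4 mol %), THF, 25 °C
Reagents that add atoms: none
Why: Negishi coupling: the primary alkylzinc bromide made by LiCl-assisted zinc insertion transmetalates to the arylpalladium bromide formed at C4 of the furan much faster than it adds to the aldehyde, and the bulky biarylphosphine suppresses β-hydride elimination.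

**Step 2**
Reactants: 4 4-(4-methylpent-3-en-1-yl)furan-2-carbaldehyde
Product: 5 [4-(4-methylpent-3-en-1-yl)furan-2-yl]methanol
Conditions: NaBH4, MeOH, 0 °C
Reagents that add atoms: none
Why: Chemoselective borohydride reduction of the aldehyde, which leaves the furan and the trisubstituted alkene untouched.

**Step 3**
Reactants: 5 [4-(4-methylpent-3-en-1-yl)furan-2-yl]methanol
Product: 6 tert-butyl(dimethyl){[4-(4-methylpent-3-en-1-yl)furan-2-yl]methoxy}silane
Conditions: TBSCl, imidazole, DMF, 0 °C to 25 °C
Reagents that add atoms: tert-butyldimethylsilyl chloride, CC(C)(C)[Si](C)(C)Cl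
Why: Standard silylation of a primary alcohol with imidazole as base and nucleophilic catalyst; the silyl ether makes the furan more electron-rich than the aldehyde did and later shields the alkene carbon next to the bridgehead.

**Step 4**
Reactants: 6 tert-butyl(dimethyl){[4-(4-methylpent-3-en-1-yl)furan-2-yl]methoxy}silane; 7 (E)-1,2-bis(phenylsulfonyl)ethene
Product: 8 racemic tert-butyl(dimethyl){[3-(4-methylpent-3-en-1-yl)-trans-5,6-bis(phenylsulfonyl)-7-oxabicyclo[2.2.1]hept-2-en-1-yl]methoxy}silane (6-exo,5-endo isomer drawn; the 6-endo,5-exo isomer is expected as well and converges in step 5)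
Conditions: 6 (1.2 equiv), 7, toluene, 50 °C, dark
Reagents that add atoms: none
Why: Concerted, asynchronous normal-electron-demand [4+2] cycloaddition (Diels–Alder reaction) between the HOMO of the electron-rich 2,4-dialkylfuran and the LUMO of the doubly sulfonyl-activated alkene; the closest known reaction type is the use of 1,2-bis(arylsulfonyl)ethenes as acetylene equivalents toward furans. The carbocyclic six-membered ring is closed by intermolecular suprafacial–suprafacial addition across furan C2 and C5, so that both new C–C bonds (C4–C5 and C6–C1 of the later cyclohexenol) form in one event while the furan oxygen becomes the one-atom bridge of a 7-oxanorbornene. The two bridgehead stereocentres arise cis to each other by the geometry of the bridge and are racemic at this stage (the absolute configuration is selected in step 8); the two sulfonyl-bearing centres are trans because the (E)-alkene geometry is retained, and their endo/exo orientation is irrelevant because both are removed in step 5. The step needs periselectivity for the furan diene over the isolated trisubstituted alkene, which the electron-poor dienophile secures, and it needs no regiocontrol because the dienophile is symmetric. Reversibility, the usual weakness of furan cycloadditions, is countered by the two donor substituents on the furan, the strongly activated dienophile and the mild temperature. The oxygen bridge made here is the design element: it holds the future carbinol oxygen, becomes the leaving group at the other bridgehead and fixes the face from which methyl enters in step 7.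

**Step 5**
Reactants: 8 racemic bis-sulfone cycloadduct
Product: 9 racemic tert-butyl(dimethyl){[(1S,4R)-3-(4-methylpent-3-en-1-yl)-7-oxabicyclo[2.2.1]hepta-2,5-dien-1-yl]methoxy}silane
Conditions: 5% Na(Hg), NaH2PO4, MeOH/THF, −20 °C
Reagents that add atoms: none
Why: Reductive elimination of a vicinal bis-sulfone (Julia-type): electron transfer cleaves one C–S bond and the resulting carbanion expels the neighbouring sulfinate, a far better leaving group than the bridging alkoxide, so that the alkene and not the ring-opened dienol is formed; no stereocentre is created.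

**Step 6**
Reactants: 9 racemic oxanorbornadiene
Product: 10 racemic tert-butyl(dimethyl){[(1S,4R)-3-(4-methylpent-3-en-1-yl)-7-oxabicyclo[2.2.1]hept-2-en-1-yl]methoxy}silane
Conditions: 2-nitrobenzenesulfonohydrazide (2 equiv), Et3N, CH2Cl2, 25 °C
Reagents that add atoms: none
Why: Diimide reduction by concerted syn transfer of two hydrogens: the strained, unhindered disubstituted alkene of the norbornadiene type reacts much faster than the trisubstituted bridge alkene and the prenyl alkene, and the neutral conditions spare the acid-labile oxabicycle and the silyl ether.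

**Step 7**
Reactants: 10 racemic oxanorbornene
Product: 11 racemic (1R,2S)-4-({[tert-butyl(dimethyl)silyl]oxy}methyl)-2-methyl-2-(4-methylpent-3-en-1-yl)cyclohex-3-en-1-ol
Conditions: MeMgBr (3 equiv), CuCl (10 mol %), PPh3 (10 mol %), toluene/Et2O, 0 °C to 25 °C; then H2O, aq. NH4Cl
Reagents that add atoms: methylmagnesium bromide, C[Mg]Br
Why: Copper-catalysed anti-SN2′ ring opening of an oxabicyclic alkene by a Grignard reagent: the methylcopper species attacks the side-chain-bearing alkene carbon on the face opposite to the oxygen bridge while the C–O bond at the substituted bridgehead breaks (the developing allyl system is tertiary at both ends and the silyloxymethyl group shields the other alkene carbon), so that the new quaternary centre carries methyl trans and the side chain cis to the liberated hydroxyl, as in the target.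

**Step 8**
Reactants: 11 racemic (1R,2S)-cyclohexenol
Product: 12 (1R,2S)-4-({[tert-butyl(dimethyl)silyl]oxy}methyl)-2-methyl-2-(4-methylpent-3-en-1-yl)cyclohex-3-en-1-yl acetate
Conditions: immobilised Candida antarctica lipase B, vinyl acetate, tert-butyl methyl ether, 35 °C, stopped near half conversion; chromatography
Reagents that add atoms: vinyl acetate, CC(=O)OC=C
Why: Lipase-catalysed kinetic resolution by irreversible transesterification: by the empirical size rule for lipases the (R)-carbinol, whose larger neighbour is the quaternary carbon, is acylated faster, which selects the (1R,2S) enantiomer as its acetate (a useful protecting group) while the unreacted (1S,2R)-alcohol is removed by chromatography.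

**Step 9**
Reactants: 12 (1R,2S)-acetate
Product: 13 (1R,2S)-4-({[tert-butyl(dimethyl)silyl]oxy}methyl)-2-{2-[(2R)-3,3-dimethyloxiran-2-yl]ethyl}-2-methylcyclohex-3-en-1-yl acetate
Conditions: D-fructose-derived Shi ketone (30 mol %), KHSO5 (as Oxone, 1.4 equiv), K2CO3, Bu4NHSO4, MeCN/dimethoxymethane, aq. Na2B4O7 buffer (pH 10.5), 0 °C
Reagents that add atoms: potassium peroxymonosulfate, [K+].[O-]S(=O)(=O)OO
Why: Shi asymmetric epoxidation: the chiral dioxirane formed from the D-fructose-derived ketone transfers oxygen through the spiro transition state to the unhindered, electron-rich prenyl alkene to set the (R)-epoxide under catalyst control, while the ring alkene is shielded by the adjacent quaternary carbon and deactivated by the allylic silyl ether.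

**Step 10**
Reactants: 13 epoxy silyl ether acetate
Product: 14 (1R,2S)-2-{2-[(2R)-3,3-dimethyloxiran-2-yl]ethyl}-4-(hydroxymethyl)-2-methylcyclohex-3-en-1-yl acetate
Conditions: Bu4NF, AcOH, THF, 0 °C to 25 °C
Reagents that add atoms: none
Why: Fluoride-induced desilylation driven by the strong Si–F bond; buffering with acetic acid keeps the medium mild enough for the acetate and the epoxide.

**Step 11**
Reactants: 14 allylic alcohol acetate
Product: 17 (1R,2S)-2-{2-[(2R)-3,3-dimethyloxiran-2-yl]ethyl}-4-ethynyl-2-methylcyclohex-3-en-1-ol, via acetoxy enal 15 (not isolated), via acetoxy enyne 16 (not isolated)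
Conditions: MnO2 (10 equiv), THF, 25 °C; then MeOH, K2CO3, dimethyl (1-diazo-2-oxopropyl)phosphonate, 25 °C, warmed to 40 °C until the acetate is gone
Reagents that add atoms: dimethyl (1-diazo-2-oxopropyl)phosphonate, CC(=O)C(=[N+]=[N-])P(=O)(OC)OC
Why: Tandem allylic oxidation and Ohira–Bestmann (Seyferth–Gilbert) homologation: MnO2 oxidises only the allylic alcohol, the diazomethylphosphonate anion released by methanolysis converts the enal into the terminal enyne (conjugate addition of methanol is blocked because the β-carbon is neopentylic), and the same K2CO3/MeOH medium removes the acetate.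

**Step 12**
Reactants: 17 hydroxy enyne (two molecules are joined)
Product: 20 (1R,1′R,2S,2′S)-4,4′-[(1E,3E)-buta-1,3-diene-1,4-diyl]bis(2-{2-[(2R)-3,3-dimethyloxiran-2-yl]ethyl}-2-methylcyclohex-3-en-1-ol), via alkenylzirconocene 18 (not isolated), via alkenylcopper 19 (not isolated)
Conditions: Cp2Zr(H)Cl (2.4 equiv), THF, 25 °C, dark; then CuCl (1.2 equiv), 0 °C to 25 °C; aq. NH4Cl
Reagents that add atoms: none
Why: Hydrozirconation followed by transmetalation to copper and homocoupling: syn addition of Zr–H places zirconium on the terminal carbon, and the alkenylcopper formed with CuCl dimerises with retention of alkene geometry, so that the central C–C bond is formed between two (E)-alkenyl units and the (E,E)-diene of the tetraene results; the hydroxyl consumes one equivalent of the hydride and is restored on work-up.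

**Compound list**

1 | 4-bromofuran-2-carbaldehyde | O=Cc1cc(Br)co1 | starting material
2 | 5-bromo-2-methylpent-2-ene | CC(C)=CCCBr | starting material
3 | (4-methylpent-3-en-1-yl)zinc bromide (not isolated) | CC(C)=CCC[Zn]Br | intermediate
4 | 4-(4-methylpent-3-en-1-yl)furan-2-carbaldehyde | O=Cc1cc(CCC=C(C)C)co1 | intermediate
5 | [4-(4-methylpent-3-en-1-yl)furan-2-yl]methanol | OCc1cc(CCC=C(C)C)co1 | intermediate
6 | tert-butyl(dimethyl){[4-(4-methylpent-3-en-1-yl)furan-2-yl]methoxy}silane | CC(C)=CCCc1coc(CO[Si](C)(C)C(C)(C)C)c1 | intermediate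
7 | (E)-1,2-bis(phenylsulfonyl)ethene | O=S(=O)(/C=C/S(=O)(=O)c1ccccc1)c1ccccc1 | starting material
8 | racemic tert-butyl(dimethyl){[3-(4-methylpent-3-en-1-yl)-trans-5,6-bis(phenylsulfonyl)-7-oxabicyclo[2.2.1]hept-2-en-1-yl]methoxy}silane (6-exo,5-endo isomer drawn) | CC(C)=CCCC1=C[C@]2(CO[Si](C)(C)C(C)(C)C)[C@@H](S(=O)(=O)c3ccccc3)[C@H](S(=O)(=O)c3ccccc3)[C@H]1O2 | intermediate
9 | racemic tert-butyl(dimethyl){[(1S,4R)-3-(4-methylpent-3-en-1-yl)-7-oxabicyclo[2.2.1]hepta-2,5-dien-1-yl]methoxy}silane | CC(C)=CCCC1=C[C@]2(CO[Si](C)(C)C(C)(C)C)C=C[C@H]1O2 | intermediate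
10 | racemic tert-butyl(dimethyl){[(1S,4R)-3-(4-methylpent-3-en-1-yl)-7-oxabicyclo[2.2.1]hept-2-en-1-yl]methoxy}silane | CC(C)=CCCC1=C[C@]2(CO[Si](C)(C)C(C)(C)C)CC[C@H]1O2 | intermediate
11 | racemic (1R,2S)-4-({[tert-butyl(dimethyl)silyl]oxy}methyl)-2-methyl-2-(4-methylpent-3-en-1-yl)cyclohex-3-en-1-ol | CC(C)=CCC[C@@]1(C)C=C(CO[Si](C)(C)C(C)(C)C)CC[C@H]1O | intermediate
12 | (1R,2S)-4-({[tert-butyl(dimethyl)silyl]oxy}methyl)-2-methyl-2-(4-methylpent-3-en-1-yl)cyclohex-3-en-1-yl acetate | CC(C)=CCC[C@@]1(C)C=C(CO[Si](C)(C)C(C)(C)C)CC[C@H]1OC(C)=O | intermediate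
13 | (1R,2S)-4-({[tert-butyl(dimethyl)silyl]oxy}methyl)-2-{2-[(2R)-3,3-dimethyloxiran-2-yl]ethyl}-2-methylcyclohex-3-en-1-yl acetate | CC1(C)O[C@@H]1CC[C@@]1(C)C=C(CO[Si](C)(C)C(C)(C)C)CC[C@H]1OC(C)=O | intermediate
14 | (1R,2S)-2-{2-[(2R)-3,3-dimethyloxiran-2-yl]ethyl}-4-(hydroxymethyl)-2-methylcyclohex-3-en-1-yl acetate | CC1(C)O[C@@H]1CC[C@@]1(C)C=C(CO)CC[C@H]1OC(C)=O | intermediate
15 | (1R,2S)-2-{2-[(2R)-3,3-dimethyloxiran-2-yl]ethyl}-4-formyl-2-methylcyclohex-3-en-1-yl acetate (not isolated) | CC1(C)O[C@@H]1CC[C@@]1(C)C=C(C=O)CC[C@H]1OC(C)=O | intermediate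
16 | (1R,2S)-2-{2-[(2R)-3,3-dimethyloxiran-2-yl]ethyl}-4-ethynyl-2-methylcyclohex-3-en-1-yl acetate (not isolated) | CC1(C)O[C@@H]1CC[C@@]1(C)C=C(C#C)CC[C@H]1OC(C)=O | intermediate
17 | (1R,2S)-2-{2-[(2R)-3,3-dimethyloxiran-2-yl]ethyl}-4-ethynyl-2-methylcyclohex-3-en-1-ol | CC1(C)O[C@@H]1CC[C@@]1(C)C=C(C#C)CC[C@H]1O | intermediate
18 | (E)-alkenylzirconocene chloride of the O-zirconated alcohol (not isolated) | CC1(C)O[C@@H]1CC[C@@]1(C)C=C(/C=C/[Zr](Cl)(C2C=CC=C2)C2C=CC=C2)CC[C@H]1O[Zr](Cl)(C1C=CC=C1)C1C=CC=C1 | intermediate
19 | (E)-alkenylcopper of the O-zirconated alcohol (not isolated) | CC1(C)O[C@@H]1CC[C@@]1(C)C=C(/C=C/[Cu])CC[C@H]1O[Zr](Cl)(C1C=CC=C1)C1C=CC=C1 | intermediate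
20 | (1R,1′R,2S,2′S)-4,4′-[(1E,3E)-buta-1,3-diene-1,4-diyl]bis(2-{2-[(2R)-3,3-dimethyloxiran-2-yl]ethyl}-2-methylcyclohex-3-en-1-ol) | CC1(C)O[C@@H]1CC[C@@]1(C)C=C(/C=C/C=C/C2=C[C@](C)(CC[C@H]3OC3(C)C)[C@H](O)CC2)CC[C@H]1O | target

**Total step count:** 12. **Longest linear sequence:** 12 steps (from 1 or 2 to 20).

**Steps most likely to fail**

1. Step 7. The methylcopper species may attack the unsubstituted alkene carbon and cleave the other C–O bond, or may fail to react at the fully substituted alkene carbon at all. The fallback exchanges the roles of the two substituents of the quaternary carbon and replaces the anti substitution by a syn carbometalation. It sets out from 1.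
   - Suzuki–Miyaura methylation (trimethylboroxine, PdCl2(dppf), K2CO3, dioxane/H2O) should give 4-methylfuran-2-carbaldehyde F1.
   - NaBH4 reduction should give (4-methylfuran-2-yl)methanol F2, and silylation with TBSCl/imidazole the silyl ether F3.
   - Cycloaddition with 7 should give the racemic methyl-substituted bis-sulfone adduct F4, Na(Hg) the methyl-substituted oxanorbornadiene F5, and diimide the methyl-substituted oxanorbornene F6.
   - FeCl3-catalysed carbomagnesiation of F6 with (4-methylpent-3-en-1-yl)magnesium bromide (from 2 and Mg), followed by β-alkoxide elimination, delivers the side chain to the methyl-bearing alkene carbon from the face of the oxygen bridge, cis to the hydroxyl. The fallback comes back to the route at 11.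

2. Step 12. The zirconium hydride may open the epoxide reductively, transmetalation may be incomplete, or the tetraene may isomerise or decompose during the copper-mediated dimerisation. The fallback uses iodo-olefination and a palladium-mediated dimerisation. It sets out from 14.
   - MnO2 alone gives acetoxy enal 15, which is now isolated.
   - Takai olefination (CrCl2, CHI3, THF/dioxane, 0 °C) should give the (E)-dienyl iodide F7.
   - Pd(PPh3)4 with (Me3Sn)2 (0.5 equiv) in dioxane stannylates half of the iodide in the flask and couples it with the rest (Stille homocoupling) to the tetraene diacetate F8.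
   - K2CO3 in MeOH removes both acetates, and the fallback comes back to the route at 20.

3. Step 8. Enzymatic acylation of the hindered carbinol may be too slow or too unselective, leaving material of low enantiomeric purity. The fallback is a covalent resolution. It sets out from racemic 11.
   - Esterification with (S)-2-methoxy-2-phenylacetic acid (EDC, DMAP, CH2Cl2) gives two diastereomeric esters, from which the (1R,2S)-configured mandelate ester F9 is separated by chromatography.
   - LiOH in THF/H2O cleaves it to the single-enantiomer (1R,2S)-alcohol F10.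
   - Acetylation (Ac2O, pyridine, DMAP) returns to the route at 12.

**Further compounds**

F1 | step 7 | 4-methylfuran-2-carbaldehyde | Cc1coc(C=O)c1
F2 | step 7 | (4-methylfuran-2-yl)methanol | Cc1coc(CO)c1
F3 | step 7 | tert-butyl(dimethyl)[(4-methylfuran-2-yl)methoxy]silane | Cc1coc(CO[Si](C)(C)C(C)(C)C)c1
F4 | step 7 | racemic tert-butyl(dimethyl){[3-methyl-trans-5,6-bis(phenylsulfonyl)-7-oxabicyclo[2.2.1]hept-2-en-1-yl]methoxy}silane (6-exo,5-endo isomer drawn) | CC1=C[C@]2(CO[Si](C)(C)C(C)(C)C)[C@@H](S(=O)(=O)c3ccccc3)[C@H](S(=O)(=O)c3ccccc3)[C@H]1O2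
F5 | step 7 | racemic tert-butyl(dimethyl){[(1S,4R)-3-methyl-7-oxabicyclo[2.2.1]hepta-2,5-dien-1-yl]methoxy}silane | CC1=C[C@]2(CO[Si](C)(C)C(C)(C)C)C=C[C@H]1O2
F6 | step 7 | racemic tert-butyl(dimethyl){[(1S,4R)-3-methyl-7-oxabicyclo[2.2.1]hept-2-en-1-yl]methoxy}silane | CC1=C[C@]2(CO[Si](C)(C)C(C)(C)C)CC[C@H]1O2
F7 | step 12 | (1R,2S)-2-{2-[(2R)-3,3-dimethyloxiran-2-yl]ethyl}-4-[(E)-2-iodoethenyl]-2-methylcyclohex-3-en-1-yl acetate | CC1(C)O[C@@H]1CC[C@@]1(C)C=C(/C=C/I)CC[C@H]1OC(C)=O
F8 | step 12 | diacetate of 20 | CC1(C)O[C@@H]1CC[C@@]1(C)C=C(/C=C/C=C/C2=C[C@](C)(CC[C@H]3OC3(C)C)[C@H](OC(C)=O)CC2)CC[C@H]1OC(C)=O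
F9 | step 8 | (1R,2S)-4-({[tert-butyl(dimethyl)silyl]oxy}methyl)-2-methyl-2-(4-methylpent-3-en-1-yl)cyclohex-3-en-1-yl (2S)-2-methoxy-2-phenylacetate | CC(C)=CCC[C@@]1(C)C=C(CO[Si](C)(C)C(C)(C)C)CC[C@H]1OC(=O)[C@@H](OC)c1ccccc1
F10 | step 8 | (1R,2S)-4-({[tert-butyl(dimethyl)silyl]oxy}methyl)-2-methyl-2-(4-methylpent-3-en-1-yl)cyclohex-3-en-1-ol, single enantiomer | CC(C)=CCC[C@@]1(C)C=C(CO[Si](C)(C)C(C)(C)C)CC[C@H]1O
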